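**Assumption:** in step 1 the (R)-ligand is taken to give the (R)-acid (the same sense as the (S)-ligand giving the (S)-acid). The acid obtained must be levorotatory; if it is not, the antipodal ligand is used.

## Retrosynthetic overview

1. Target 15 ⇒ arene 8 + pyranone 12 + one CH2 unit, joined last by a Mannich/Michael three-component coupling at the only free ring CH of 8.
2. 8 ⇒ 7 by the key bond, the aryl O–CH3 bond: a chelation-gated copper O-methylation that picks the unhindered, hydrogen-bonded 6-OH (new).
3. 7 ⇒ 5 (C-prenylation at one of two equivalent CH positions) ⇒ phloroglucinol 3 + (R)-acid 2 (Friedel–Crafts); 2 ⇐ tiglic acid 1 by asymmetric hydrogenation, which sets the only stereocentre.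
4. 12 ⇐ methyl 3-oxopentanoate 9 + Weinreb amide 10 (dianion acylation, then C–O lactonisation).
5. Rings: the benzene ring is bought as phloroglucinol; the pyranone is the only ring made (step 5), before the final coupling.

## Route

**Step 1**
Reactants: 1 tiglic acid [(2E)-2-methylbut-2-enoic acid]
Product: 2 (2R)-2-methylbutanoic acid
Conditions: Ru(OAc)2[(R)-H8-BINAP] (0.5 mol %), H2 (4 atm), MeOH, 20 °C
Reagents that add atoms: none
Why: Carboxylate-directed Ru(II)–biaryl-bisphosphine asymmetric hydrogenation (Noyori type) of the trisubstituted enoic acid adds H2 to one enantioface of C2=C3 and so sets the (R) stereocentre (about 95–97% ee expected).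

**Step 2**
Reactants: 2 (2R)-2-methylbutanoic acid, 3 phloroglucinol (benzene-1,3,5-triol)
Product: 5 (2R)-2-methyl-1-(2,4,6-trihydroxyphenyl)butan-1-one, via (2R)-2-methylbutanoyl chloride 4 (not isolated)
Conditions: (COCl)2, cat. DMF, CH2Cl2, 0 °C → rt; then 3, AlCl3 (3.5 equiv), PhNO2/CH2Cl2, 0 °C → rt; 1 M HCl
Reagents that add atoms: none
Why: Friedel–Crafts C-acylation of the threefold-symmetric, very electron-rich arene stops at the mono-ketone because the product is deactivated as its aluminium chelate, and the low temperature is chosen to keep the α-stereocentre from enolising.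

**Step 3**
Reactants: 5 (2R)-2-methyl-1-(2,4,6-trihydroxyphenyl)butan-1-one, 6 prenyl bromide (1-bromo-3-methylbut-2-ene)
Product: 7 (2R)-2-methyl-1-[2,4,6-trihydroxy-3-(3-methylbut-2-en-1-yl)phenyl]butan-1-one
Conditions: 6 (0.95 equiv), 5% aq. KOH (1.0 equiv), 0 °C, 1 h; then 1 M HCl
Reagents that add atoms: none
Why: Base-mediated C-alkylation (C-prenylation) of the ambident phloroglucinolate at one of its two equivalent ring CH positions, where water favours C- over O-alkylation, a slight deficit of bromide limits diprenylation, and the ketone α-CH is not touched because the carbonyl is part of a vinylogous carboxylate.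

**Step 4**
Reactants: 7 (2R)-2-methyl-1-[2,4,6-trihydroxy-3-(3-methylbut-2-en-1-yl)phenyl]butan-1-one
Product: 8 (2R)-1-[2,4-dihydroxy-6-methoxy-3-(3-methylbut-2-en-1-yl)phenyl]-2-methylbutan-1-one
Conditions: Cu(OAc)2 (2.2 equiv), TMEDA (2.2 equiv), MeB(OH)2 (1.5 equiv), 4 Å MS, ClCH2CH2Cl, Ar, 50 °C; aq. Na2EDTA/NH4Cl work-up
Reagents that add atoms: methylboronic acid, CB(O)O
Why: Proposed new method: a chelation-gated Chan–Lam O-methylation in which the substrate is its own directing ligand – acetate is too weak a base to metalate the free 4-OH, but the 6-OH/C=O pair is deprotonated on forming a six-membered Cu(II) chelate (the 2-OH chelate is disfavoured because the 3-prenyl CH2 clashes with an NMe2 arm of TMEDA), MeB(OH)2 transmetalates at that copper, a second Cu(II) oxidises it to a Cu(III)(Me)(aryloxide), and C–O reductive elimination can only place the methyl on the copper-bound O6, the reverse of the 4-OH-first order of base/SN2 methylation; the closest known reaction type is the Cu(II)-mediated Chan–Lam oxidative O-methylation of simple phenols with methylboronic acid, run here without O2 to spare the electron-rich ring.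

**Step 5**
Reactants: 9 methyl 3-oxopentanoate, 10 N-methoxy-N-methylpropanamide
Product: 12 6-ethyl-4-hydroxy-5-methyl-2H-pyran-2-one, via methyl 4-methyl-3,5-dioxoheptanoate 11 (not isolated)
Conditions: LDA (2.2 equiv), THF, −78 → 0 °C; 10, −78 → 0 °C; aq. HCl; crude, then DBU (1.5 equiv), PhMe, 110 °C; acidify
Reagents that add atoms: none
Why: Weiler-type dianion γ-acylation (Claisen-type) with the Weinreb amide gives the 3,5-diketo ester, whose C5 enol oxygen then attacks the ester under DBU in a 6-exo-trig lactonisation (C–O ring closure) with loss of methanol to give the stabilised 4-hydroxy-2-pyranone.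

**Step 6**
Reactants: 12 6-ethyl-4-hydroxy-5-methyl-2H-pyran-2-one, 8 (2R)-1-[2,4-dihydroxy-6-methoxy-3-(3-methylbut-2-en-1-yl)phenyl]-2-methylbutan-1-one
Product: 15 3-({2,4-dihydroxy-6-methoxy-5-[(2R)-2-methylbutanoyl]-3-(3-methylbut-2-en-1-yl)phenyl}methyl)-6-ethyl-4-hydroxy-5-methyl-2H-pyran-2-one, via 3-[(dimethylamino)methyl]-6-ethyl-4-hydroxy-5-methyl-2H-pyran-2-one 13 (not isolated), via 6-ethyl-5-methyl-3-methylidene-2H-pyran-2,4(3H)-dione 14 (not isolated)
Conditions: 12, Me2N+=CH2 I− (1.05 equiv), MeCN, rt, 1 h; then 8 (1.0 equiv), 70 °C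
Reagents that add atoms: Eschenmoser's salt (N,N-dimethylmethyleneiminium iodide), C=[N+](C)C.[I-]
Why: Mannich aminomethylation of pyranone C3, thermal loss of dimethylamine to the 3-methylidene-pyrandione (a vinylogous o-quinone methide) and Friedel–Crafts-type Michael addition of the only free ring CH of 8 (a carba-Betti-type three-component coupling) build the methylene bridge under near-neutral conditions that leave the prenyl group and the stereocentre untouched.

## Compound list

1 | tiglic acid, (2E)-2-methylbut-2-enoic acid | C/C=C(\C)C(=O)O | starting material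
2 | (2R)-2-methylbutanoic acid | CC[C@@H](C)C(=O)O | intermediate
3 | phloroglucinol (benzene-1,3,5-triol) | Oc1cc(O)cc(O)c1 | starting material
4 | (2R)-2-methylbutanoyl chloride | CC[C@@H](C)C(=O)Cl | intermediate
5 | (2R)-2-methyl-1-(2,4,6-trihydroxyphenyl)butan-1-one | CC[C@@H](C)C(=O)c1c(O)cc(O)cc1O | intermediate
6 | prenyl bromide (1-bromo-3-methylbut-2-ene) | CC(C)=CCBr | starting material
7 | (2R)-2-methyl-1-[2,4,6-trihydroxy-3-(3-methylbut-2-en-1-yl)phenyl]butan-1-one | CC[C@@H](C)C(=O)c1c(O)cc(O)c(CC=C(C)C)c1O | intermediate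
8 | (2R)-1-[2,4-dihydroxy-6-methoxy-3-(3-methylbut-2-en-1-yl)phenyl]-2-methylbutan-1-one | CC[C@@H](C)C(=O)c1c(OC)cc(O)c(CC=C(C)C)c1O | intermediate
9 | methyl 3-oxopentanoate | CCC(=O)CC(=O)OC | starting material
10 | N-methoxy-N-methylpropanamide | CCC(=O)N(C)OC | starting material
11 | methyl 4-methyl-3,5-dioxoheptanoate | CCC(=O)C(C)C(=O)CC(=O)OC | intermediate
12 | 6-ethyl-4-hydroxy-5-methyl-2H-pyran-2-one | CCc1oc(=O)cc(O)c1C | intermediate
13 | 3-[(dimethylamino)methyl]-6-ethyl-4-hydroxy-5-methyl-2H-pyran-2-one | CCc1oc(=O)c(CN(C)C)c(O)c1C | intermediate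
14 | 6-ethyl-5-methyl-3-methylidene-2H-pyran-2,4(3H)-dione | CCC1=C(C)C(=O)C(=C)C(=O)O1 | intermediate
15 | 3-({2,4-dihydroxy-6-methoxy-5-[(2R)-2-methylbutanoyl]-3-(3-methylbut-2-en-1-yl)phenyl}methyl)-6-ethyl-4-hydroxy-5-methyl-2H-pyran-2-one | CCc1oc(=O)c(Cc2c(O)c(CC=C(C)C)c(O)c(C(=O)[C@H](C)CC)c2OC)c(O)c1C | target

## Step count and risks

Total step count: 6. Longest linear sequence: 5 (steps 1, 2, 3, 4, 6).

**Step 4 (the new step).** Copper may be held as an unreactive chelate, methyl may go to the 4-OH or 2-OH, or the electron-rich ring may be oxidised. The fallback uses known chemistry and sets out from 7. MOMCl (1.05 equiv) and iPr2NEt in CH2Cl2 at 0 °C protect the most acidic, non-chelated 4-OH to give (2R)-1-[2,6-dihydroxy-4-(methoxymethoxy)-3-(3-methylbut-2-en-1-yl)phenyl]-2-methylbutan-1-one F1. MeI and K2CO3 in acetone then methylate the less hindered ortho-OH, while the prenyl-flanked OH stays locked in its hydrogen bond, to give (2R)-1-[2-hydroxy-6-methoxy-4-(methoxymethoxy)-3-(3-methylbut-2-en-1-yl)phenyl]-2-methylbutan-1-one F2. HCl in MeOH at rt removes the acetal, and the route is rejoined at 8.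

**Step 3.** Direct C-prenylation may give mostly diprenyl and O-prenyl products. The fallback places the prenyl group by rearrangement and sets out from 5. MOMCl (2.2 equiv) and iPr2NEt give (2R)-1-[2-hydroxy-4,6-bis(methoxymethoxy)phenyl]-2-methylbutan-1-one F3. Mitsunobu etherification of the remaining chelated OH with 3-methylbut-2-en-1-ol (PPh3, DIAD, THF) gives (2R)-1-[2,4-bis(methoxymethoxy)-6-[(3-methylbut-2-en-1-yl)oxy]phenyl]-2-methylbutan-1-one F4. A tandem aromatic Claisen/Cope rearrangement (PhNEt2, about 190 °C, or Eu(fod)3 catalysis at lower temperature) moves the prenyl group to the carbon para to the freed OH, between the two protected oxygens, to give (2R)-1-[6-hydroxy-2,4-bis(methoxymethoxy)-3-(3-methylbut-2-en-1-yl)phenyl]-2-methylbutan-1-one F5. HCl in MeOH at rt removes both acetals, and the route is rejoined at 7.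

**Step 2.** The Lewis-acid acylation may erode the α-stereocentre or give ester and diacyl side products. The fallback makes the ketone by addition of an aryllithium to an amide and sets out from 2 and 3. Acid 2 is converted with CDI and MeNHOMe·HCl into (2R)-N-methoxy-N,2-dimethylbutanamide F6. Phloroglucinol 3 is converted with MOMCl and NaH in DMF into 1,3,5-tris(methoxymethoxy)benzene F7. Ortho-lithiation of F7 (n-BuLi, THF, 0 °C) and addition to F6 give (2R)-2-methyl-1-[2,4,6-tris(methoxymethoxy)phenyl]butan-1-one F8; the ketone is released only on quench, so it is not exposed to base. HCl in MeOH at rt removes the acetals, and the route is rejoined at 5.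

## Further compounds

F1 | step 4 | (2R)-1-[2,6-dihydroxy-4-(methoxymethoxy)-3-(3-methylbut-2-en-1-yl)phenyl]-2-methylbutan-1-one | CC[C@@H](C)C(=O)c1c(O)cc(OCOC)c(CC=C(C)C)c1O
F2 | step 4 | (2R)-1-[2-hydroxy-6-methoxy-4-(methoxymethoxy)-3-(3-methylbut-2-en-1-yl)phenyl]-2-methylbutan-1-one | CC[C@@H](C)C(=O)c1c(OC)cc(OCOC)c(CC=C(C)C)c1O
F3 | step 3 | (2R)-1-[2-hydroxy-4,6-bis(methoxymethoxy)phenyl]-2-methylbutan-1-one | CC[C@@H](C)C(=O)c1c(O)cc(OCOC)cc1OCOC
F4 | step 3 | (2R)-1-[2,4-bis(methoxymethoxy)-6-[(3-methylbut-2-en-1-yl)oxy]phenyl]-2-methylbutan-1-one | CC[C@@H](C)C(=O)c1c(OCC=C(C)C)cc(OCOC)cc1OCOC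
F5 | step 3 | (2R)-1-[6-hydroxy-2,4-bis(methoxymethoxy)-3-(3-methylbut-2-en-1-yl)phenyl]-2-methylbutan-1-one | CC[C@@H](C)C(=O)c1c(O)cc(OCOC)c(CC=C(C)C)c1OCOC
F6 | step 2 | (2R)-N-methoxy-N,2-dimethylbutanamide | CC[C@@H](C)C(=O)N(C)OC
F7 | step 2 | 1,3,5-tris(methoxymethoxy)benzene | COCOc1cc(OCOC)cc(OCOC)c1
F8 | step 2 | (2R)-2-methyl-1-[2,4,6-tris(methoxymethoxy)phenyl]butan-1-one | CC[C@@H](C)C(=O)c1c(OCOC)cc(OCOC)cc1OCOC
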